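**Retrosynthetic overview**

- The strategy rests on ring A (C1–C5, C10). Oxygen on C1 and C2, the carbon C15 on C4 and the quaternary C10 bearing C14 are the substitution pattern of the para-quinone of methyl 3-methoxysalicylate, and O9 next to C10 is the oxygen of a 1-silyloxybutadiene.
- Late disconnections: the C14 silyl ether, the O1 tiglate and the O2/O9 acetates (O1 and O2 are told apart through a cyclic orthoacetate); then C7–C11 (conjugate addition to a Δ7-9-one) and C4–C15 (methyl addition to the C4 vinylogous ester with carbonyl transposition).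
- Key disconnection: C5–C6 and C9–C10 by an enantioselective quinone Diels–Alder reaction, followed by epimerisation of C5 to the trans ring fusion.
- Ring order: ring A comes from the arene (dearomatised to the quinone); ring B is closed by the [4+2] cycloaddition.

Key step: step 3

Convention: eudesmane numbering throughout (ring A = C1–C5 and C10, ring B = C5–C10, C14 on C10, C15 on C4, isopropenyl C11–C13 on C7), also for the decalin names; β is the face of C14, α the opposite face.

Assumption: the (S,S) ligand is taken to shield the quinone face that leads to 5; if the sense of induction is the reverse, the equally available (R,R) ligand is used.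

**Route**

Step 1
Reactants: 1 methyl 3-methoxysalicylate
Product: 2 2-methoxy-6-(methoxycarbonyl)-1,4-benzoquinone
Conditions: (KSO3)2NO (2.5 equiv), KH2PO4 buffer, H2O/acetone, 0 °C to rt; used at once
Reagents that add atoms: potassium nitrosodisulfonate, [O]N(S(=O)(=O)[O-])S(=O)(=O)[O-].[K+].[K+]
Why: Teuber oxidation, in which the nitrosodisulfonate radical abstracts the phenolic hydrogen and a second equivalent oxygenates the only free para position (both ortho positions are blocked), the adduct collapsing to the para-quinone.

Step 2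
Reactants: 3 crotonaldehyde
Product: 4 (E)-1-(tert-butyldimethylsilyloxy)buta-1,3-diene
Conditions: TBSOTf, Et3N, Et2O, 0 °C; distillation
Reagents that add atoms: tert-butyldimethylsilyl triflate, CC(C)(C)[Si](C)(C)OS(=O)(=O)C(F)(F)F
Why: Silyl dienol ether formation by soft enolisation, the O-silylated enal losing a γ-proton to the amine to give the conjugated diene with the E enol ether favoured.

Step 3
Reactants: 2 2-methoxy-6-(methoxycarbonyl)-1,4-benzoquinone; 4 (E)-1-(tert-butyldimethylsilyloxy)buta-1,3-diene
Product: 5 cis-fused adduct, methyl 9α-(tert-butyldimethylsilyloxy)-2-methoxy-1,4-dioxo-5β-H-decal-2,7-diene-10β-carboxylate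
Conditions: 4 (1.5 equiv), Cu(OTf)2 (10 mol%), 2,2'-isopropylidenebis[(4S)-4-tert-butyl-2-oxazoline] (11 mol%), 4 Å MS, CH2Cl2, −78 °C
Reagents that add atoms: none
Why: A concerted, asynchronous suprafacial [4+2] cycloaddition of the diene to the C5–C10 alkene of the copper-chelated quinone, the closest known reaction type being the chiral Lewis acid catalysed Diels–Alder reaction of 2-alkoxycarbonyl-1,4-benzoquinones with 1-oxygenated dienes. Ring B is closed by intermolecular annulation, the six-membered ring arising from formation of C5–C6 and C9–C10 in one event. C5 and C10 are set cis by suprafacial addition to the alkene, C9 is set by the endo transition state (diene under the ring A carbonyls, so the E-silyloxy group ends up cis to C1 and trans to the C14 ester), and the absolute configuration is set by the ligand, which shields one face of the quinone held in a six-membered chelate through the C1 ketone and ester oxygens. Site selectivity is secured because the C5–C10 alkene carries three carbonyl groups and is the one activated by the chelate, whereas C2–C3 is deactivated by its methoxy group. Regioselectivity is secured because the nucleophilic unsubstituted diene terminus bonds to C5, the β carbon of the alkylidene β-keto ester, which places the oxygenated terminus on C10.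

Step 4
Reactants: 5 cis-fused adduct
Product: 6 trans-fused adduct, methyl 9α-(tert-butyldimethylsilyloxy)-2-methoxy-1,4-dioxo-trans-decal-2,7-diene-10β-carboxylate (5α-H)
Conditions: DBU (0.2 equiv), THF, rt
Reagents that add atoms: none
Why: Base-mediated thermodynamic epimerisation through the C4 enolate, C5 being the only acidic ring-fusion position and aromatisation being blocked by the quaternary C10, which should place H5 on the α face, anti to the C10 ester.

Step 5
Reactants: 6 trans-fused adduct
Product: 7 methyl 9α-hydroxy-2-methoxy-1,4-dioxo-trans-decal-2,7-diene-10β-carboxylate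
Conditions: HF·pyridine, pyridine, THF, 0 °C to rt
Reagents that add atoms: none
Why: Fluoride cleavage of the silyl ether in a weakly acidic buffered medium, which should avoid retro-aldol opening of the β-hydroxy ketone and leave the vinylogous ester untouched.

Step 6
Reactants: 7 9α-hydroxy enedione ester
Product: 8 methyl 1β,9α-dihydroxy-2-methoxy-4-oxo-trans-decal-2,7-diene-10β-carboxylate
Conditions: Me4NBH(OAc)3 (5 equiv), MeCN/AcOH 1:1, −30 °C
Reagents that add atoms: none
Why: Evans–Saksena reduction, in which the borohydride bound to the pseudoaxial 9α oxygen delivers hydride to the α face of the C1 ketone, the only β-hydroxy ketone, giving the 1β alcohol anti to the C9 hydroxyl while the C4 vinylogous ester carbonyl and the ester are not reduced.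

Step 7
Reactants: 8 1β,9α-dihydroxy vinylogous ester
Product: 10 methyl 1β,9α-dihydroxy-4-methyl-2-oxo-trans-decal-3,7-diene-10β-carboxylate, via tertiary C4 carbinol 9 (not isolated)
Conditions: MeLi (5 equiv), CeCl3 (5 equiv), THF, −78 °C; then 1 M HCl, THF, 0 °C to rt
Reagents that add atoms: methyllithium, [Li]C; water, O
Why: Stork–Danheiser transposition, the organocerium reagent adding 1,2 to the C4 vinylogous ester carbonyl without enolisation (the hindered C10 ester flanked by two alkoxides should react more slowly at −78 °C) and acid then ionising the tertiary allylic carbinol and hydrolysing the enol ether to the 4-methyl-Δ3-2-one.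

Step 8
Reactants: 10 hydroxy enone ester
Product: 11 10β-(hydroxymethyl)-4-methyl-trans-decal-3,7-diene-1β,2β,9α-triol (the 1β,2β,9α,14-tetraol)
Conditions: LiAlH4, THF, −78 °C to rt; H2O, NaOH work-up
Reagents that add atoms: none
Why: Hydride reduction, the enone being reduced 1,2 at low temperature from the α face because the axial C10 ester blocks the β face in a 1,3-diaxial sense, which sets the pseudoaxial 2β alcohol, and the ester being reduced to the C14 alcohol on warming.

Step 9
Reactants: 11 tetraol
Product: 12 10β-(tert-butyldimethylsilyloxymethyl)-4-methyl-trans-decal-3,7-diene-1β,2β,9α-triol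
Conditions: TBSCl (1.1 equiv), imidazole, DMF, 0 °C
Reagents that add atoms: tert-butyldimethylsilyl chloride, CC(C)(C)[Si](C)(C)Cl
Why: Silyl ether formation selective for the only primary hydroxyl, the three secondary hydroxyls being hindered.

Step 10
Reactants: 12 14-O-silyl triol
Product: 13 1β,2β-O-(1-methoxyethylidene) orthoester of 12 with free 9α-hydroxyl (both epimers at the orthoester carbon)
Conditions: MeC(OMe)3, PPTS (cat.), CH2Cl2, rt; Et3N quench
Reagents that add atoms: trimethyl orthoacetate, CC(OC)(OC)OC
Why: Acid-catalysed orthoester exchange, O1 and O2 being the only cis pair that can close a five-membered ring (O9 is anti to every other oxygen), the new orthoester centre being without consequence.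

Step 11
Reactants: 13 orthoester 9α-ol
Product: 14 10β-(tert-butyldimethylsilyloxymethyl)-1β,2β-(1-methoxyethylidenedioxy)-4-methyl-trans-decal-3,7-dien-9-one
Conditions: MnO2 (excess), CH2Cl2, rt
Reagents that add atoms: none
Why: MnO2 oxidation of the only free allylic alcohol to the Δ7-9-one under neutral conditions that keep the orthoester.

Step 12
Reactants: 14 Δ7-9-one; 15 isopropenylmagnesium bromide
Product: 16 14-(tert-butyldimethylsilyloxy)-1β,2β-(1-methoxyethylidenedioxy)-7-epi-eudesma-3,11-dien-9-one (7α-isopropenyl)
Conditions: 15 (2 equiv), CuBr·SMe2 (20 mol%), THF, −78 to −40 °C; aq. NH4Cl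
Reagents that add atoms: none
Why: Copper-catalysed conjugate addition of the Grignard reagent, the stereoelectronically preferred axial attack on the trans-fused cyclohexenone through a chair-like enolate placing the isopropenyl group on the α face of C7, while the neopentyl C9 carbonyl resists 1,2-addition.

Step 13
Reactants: 16 7α-isopropenyl-9-one
Product: 17 14-(tert-butyldimethylsilyloxy)-1β,2β-(1-methoxyethylidenedioxy)-7-epi-eudesma-3,11-dien-9α-ol
Conditions: LiBH(s-Bu)3, THF, −78 °C; then NaOH, H2O2, 0 °C
Reagents that add atoms: none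
Why: Reduction with a bulky trialkylborohydride, which attacks the C9 ketone along the equatorial trajectory because the axial approach on the α face is closed by the syn-axial 7α-isopropenyl group, giving the axial 9α alcohol.

Step 14
Reactants: 17 9α-ol
Product: 18 9α-acetoxy-14-(tert-butyldimethylsilyloxy)-1β,2β-(1-methoxyethylidenedioxy)-7-epi-eudesma-3,11-diene
Conditions: Ac2O, DMAP, Et3N, CH2Cl2, rt to 40 °C
Reagents that add atoms: acetic anhydride, CC(=O)OC(C)=O
Why: DMAP-catalysed acylation of the only free hydroxyl in a basic medium that leaves the orthoester intact.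

Step 15
Reactants: 18 9α-acetate orthoester
Product: 19 2β,9α-diacetoxy-14-(tert-butyldimethylsilyloxy)-7-epi-eudesma-3,11-dien-1β-ol
Conditions: AcOH/H2O/THF, rt, short reaction time
Reagents that add atoms: water, O
Why: Mild acid hydrolysis of the cyclic orthoester through the dioxolanylium ion and its hydrate, which opens with the known stereoelectronic preference for the ester on the (pseudo)axial oxygen, here O2, and frees the equatorial C1 hydroxyl.

Step 16
Reactants: 19 diacetate 1β-ol
Product: 20 2β,9α-diacetoxy-14-(tert-butyldimethylsilyloxy)-7-epi-eudesma-3,11-dien-1β-yl tiglate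
Conditions: tiglic acid, 2,4,6-trichlorobenzoyl chloride, Et3N, toluene, rt; then 19, DMAP, rt to 50 °C
Reagents that add atoms: tiglic acid, C/C=C(\C)C(=O)O
Why: Yamaguchi esterification, the mixed anhydride made in the flask transferring the tigloyl group through DMAP to the last free hydroxyl with the stable E geometry retained.

Step 17
Reactants: 20 silyl ether
Product: 21 target, 2β,9α-diacetoxy-14-hydroxy-7-epi-eudesma-3,11-dien-1β-yl tiglate (CNP0267061.1)
Conditions: HF·pyridine, pyridine, THF, 0 °C to rt
Reagents that add atoms: none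
Why: Fluoride cleavage of the primary silyl ether under weakly acidic conditions, which should keep the three esters in place and suppress 1,3-acyl migration to the freed C14 hydroxyl.

**Compound list**

1 | methyl 3-methoxysalicylate | COC(=O)c1cccc(OC)c1O | starting material
2 | 2-methoxy-6-(methoxycarbonyl)-1,4-benzoquinone | COC(=O)C1=CC(=O)C=C(OC)C1=O | intermediate
3 | crotonaldehyde | C/C=C/C=O | starting material
4 | (E)-1-(tert-butyldimethylsilyloxy)buta-1,3-diene | C=C/C=C/O[Si](C)(C)C(C)(C)C | intermediate
5 | cis-fused adduct, methyl 9α-(tert-butyldimethylsilyloxy)-2-methoxy-1,4-dioxo-5β-H-decal-2,7-diene-10β-carboxylate | C1=C[C@H](O[Si](C)(C)C(C)(C)C)[C@@]2(C(=O)OC)[C@@H](C1)C(=O)C=C(OC)C2=O | intermediate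
6 | trans-fused adduct (5α-H epimer of 5) | C1=C[C@H](O[Si](C)(C)C(C)(C)C)[C@@]2(C(=O)OC)[C@H](C1)C(=O)C=C(OC)C2=O | intermediate
7 | methyl 9α-hydroxy-2-methoxy-1,4-dioxo-trans-decal-2,7-diene-10β-carboxylate | C1=C[C@H](O)[C@@]2(C(=O)OC)[C@H](C1)C(=O)C=C(OC)C2=O | intermediate
8 | methyl 1β,9α-dihydroxy-2-methoxy-4-oxo-trans-decal-2,7-diene-10β-carboxylate | C1=C[C@H](O)[C@@]2(C(=O)OC)[C@H](C1)C(=O)C=C(OC)[C@@H]2O | intermediate
9 | methyl 1β,4,9α-trihydroxy-2-methoxy-4-methyl-trans-decal-2,7-diene-10β-carboxylate (C4 configuration not defined, lost in the same step) | C1=C[C@H](O)[C@@]2(C(=O)OC)[C@H](C1)C(C)(O)C=C(OC)[C@@H]2O | intermediate (not isolated)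
10 | methyl 1β,9α-dihydroxy-4-methyl-2-oxo-trans-decal-3,7-diene-10β-carboxylate | C1=C[C@H](O)[C@@]2(C(=O)OC)[C@H](C1)C(C)=CC(=O)[C@@H]2O | intermediate
11 | 10β-(hydroxymethyl)-4-methyl-trans-decal-3,7-diene-1β,2β,9α-triol | C1=C[C@H](O)[C@@]2(CO)[C@H](C1)C(C)=C[C@H](O)[C@@H]2O | intermediate
12 | 10β-(tert-butyldimethylsilyloxymethyl)-4-methyl-trans-decal-3,7-diene-1β,2β,9α-triol | C1=C[C@H](O)[C@@]2(CO[Si](C)(C)C(C)(C)C)[C@H](C1)C(C)=C[C@H](O)[C@@H]2O | intermediate
13 | 1β,2β-O-(1-methoxyethylidene) orthoester of 12, 9α-ol (orthoester carbon: both epimers) | C1=C[C@H](O)[C@@]2(CO[Si](C)(C)C(C)(C)C)[C@H](C1)C(C)=C[C@H](OC3(C)OC)[C@@H]2O3 | intermediate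
14 | 10β-(tert-butyldimethylsilyloxymethyl)-1β,2β-(1-methoxyethylidenedioxy)-4-methyl-trans-decal-3,7-dien-9-one | C1=CC(=O)[C@@]2(CO[Si](C)(C)C(C)(C)C)[C@H](C1)C(C)=C[C@H](OC3(C)OC)[C@@H]2O3 | intermediate
15 | isopropenylmagnesium bromide | C=C(C)[Mg]Br | starting material
16 | 14-(tert-butyldimethylsilyloxy)-1β,2β-(1-methoxyethylidenedioxy)-7-epi-eudesma-3,11-dien-9-one | C=C(C)[C@@H]1CC(=O)[C@@]2(CO[Si](C)(C)C(C)(C)C)[C@H](C1)C(C)=C[C@H](OC3(C)OC)[C@@H]2O3 | intermediate
17 | 14-(tert-butyldimethylsilyloxy)-1β,2β-(1-methoxyethylidenedioxy)-7-epi-eudesma-3,11-dien-9α-ol | C=C(C)[C@@H]1C[C@H](O)[C@@]2(CO[Si](C)(C)C(C)(C)C)[C@H](C1)C(C)=C[C@H](OC3(C)OC)[C@@H]2O3 | intermediate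
18 | 9α-acetoxy-14-(tert-butyldimethylsilyloxy)-1β,2β-(1-methoxyethylidenedioxy)-7-epi-eudesma-3,11-diene | C=C(C)[C@@H]1C[C@H](OC(C)=O)[C@@]2(CO[Si](C)(C)C(C)(C)C)[C@H](C1)C(C)=C[C@H](OC3(C)OC)[C@@H]2O3 | intermediate
19 | 2β,9α-diacetoxy-14-(tert-butyldimethylsilyloxy)-7-epi-eudesma-3,11-dien-1β-ol | C=C(C)[C@@H]1C[C@H](OC(C)=O)[C@@]2(CO[Si](C)(C)C(C)(C)C)[C@H](C1)C(C)=C[C@H](OC(C)=O)[C@@H]2O | intermediate
20 | 2β,9α-diacetoxy-14-(tert-butyldimethylsilyloxy)-7-epi-eudesma-3,11-dien-1β-yl tiglate | C=C(C)[C@@H]1C[C@H](OC(C)=O)[C@@]2(CO[Si](C)(C)C(C)(C)C)[C@H](C1)C(C)=C[C@H](OC(C)=O)[C@@H]2OC(=O)/C(C)=C/C | intermediate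
21 | 2β,9α-diacetoxy-14-hydroxy-7-epi-eudesma-3,11-dien-1β-yl tiglate (CNP0267061.1) | C=C(C)[C@@H]1C[C@H](OC(C)=O)[C@@]2(CO)[C@H](C1)C(C)=C[C@H](OC(C)=O)[C@@H]2OC(=O)/C(C)=C/C | target

**Step count and risks**

Total step count: 17. Longest linear sequence: 16 steps (step 1, then steps 3 to 17); the diene branch (step 2) joins at step 3.

Steps most likely to fail:

1. Step 3 (key step). The Lewis acid may desilylate the dienol ether or divert it into a stepwise Mukaiyama–Michael addition that does not close ring B, and the facial selectivity may be low or opposite. Fallback: 2 and 4 are combined without catalyst in toluene at 0 °C to rt, where the ester-activated quinone alkene should react in a thermal endo cycloaddition. This gives 5 as a racemate, that is together with its enantiomer, the ent-cis-adduct F1. The two are separated by preparative chromatography on a chiral stationary phase, and the route is rejoined at 5.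

2. Step 4. The equilibrium may not favour the trans fusion strongly enough, or the base may open the non-enolisable β-keto ester by retro-Claisen cleavage. Fallback: the epimerisation is moved behind the C1 reduction. Setting out from 5, desilylation with HF·pyridine gives the cis-fused hydroxy enedione F2, and Me4NBH(OAc)3 reduction, directed by the C9 hydroxyl as in step 6, gives the cis-fused diol F3. F3 no longer holds a β-keto ester, and methoxide exchange at its methyl ester and methyl vinylogous ester is degenerate, so C5 can be equilibrated with NaOMe in MeOH. The route is rejoined at 8.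

3. Step 7. Competing addition to the C10 ester, enolisation at C5 or retro-aldol cleavage of the alkoxides may erode the chemoselectivity of the methyl addition. Fallback: the methyl group is brought in with a cuprate, which leaves esters alone. Setting out from 8, Luche reduction (NaBH4, CeCl3, MeOH) of the C4 carbonyl gives the C4 allylic alcohol F4, which dilute acid transposes to the 4-unsubstituted enone F5. Me2CuLi with Me3SiCl and Et3N adds methyl to C4 and traps the enolate and both hydroxyls as the tris(trimethylsilyl) compound F6. Saegusa–Ito oxidation with Pd(OAc)2 in MeCN restores the C3–C4 double bond in the bis-silylated enone F7, and dilute acid removes the silyl ethers. The route is rejoined at 10.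

**Further compounds**

F1 | step 3 | ent-cis-adduct (enantiomer of 5) | C1=C[C@@H](O[Si](C)(C)C(C)(C)C)[C@]2(C(=O)OC)[C@H](C1)C(=O)C=C(OC)C2=O
F2 | step 4 | cis-fused hydroxy enedione, methyl 9α-hydroxy-2-methoxy-1,4-dioxo-5β-H-decal-2,7-diene-10β-carboxylate | C1=C[C@H](O)[C@@]2(C(=O)OC)[C@@H](C1)C(=O)C=C(OC)C2=O
F3 | step 4 | cis-fused diol, methyl 1β,9α-dihydroxy-2-methoxy-4-oxo-5β-H-decal-2,7-diene-10β-carboxylate | C1=C[C@H](O)[C@@]2(C(=O)OC)[C@@H](C1)C(=O)C=C(OC)[C@@H]2O
F4 | step 7 | C4 allylic alcohol, methyl 1β,4,9α-trihydroxy-2-methoxy-trans-decal-2,7-diene-10β-carboxylate (C4 configuration not defined) | C1=C[C@H](O)[C@@]2(C(=O)OC)[C@H](C1)C(O)C=C(OC)[C@@H]2O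
F5 | step 7 | 4-unsubstituted enone, methyl 1β,9α-dihydroxy-2-oxo-trans-decal-3,7-diene-10β-carboxylate | C1=C[C@H](O)[C@@]2(C(=O)OC)[C@H](C1)C=CC(=O)[C@@H]2O
F6 | step 7 | tris(trimethylsilyl) compound, methyl 4-methyl-1β,2,9α-tris(trimethylsilyloxy)-trans-decal-2,7-diene-10β-carboxylate (C4 configuration not defined) | C1=C[C@H](O[Si](C)(C)C)[C@@]2(C(=O)OC)[C@H](C1)C(C)C=C(O[Si](C)(C)C)[C@@H]2O[Si](C)(C)C
F7 | step 7 | bis-silylated enone, methyl 4-methyl-2-oxo-1β,9α-bis(trimethylsilyloxy)-trans-decal-3,7-diene-10β-carboxylate | C1=C[C@H](O[Si](C)(C)C)[C@@]2(C(=O)OC)[C@H](C1)C(C)=CC(=O)[C@@H]2O[Si](C)(C)C
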